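Readings and results come from a simulation for substances that don't exist.

- The noon readings rule out a constant rate of bis adduct formation: in the noon run, the mean rate up to 4.00 h is 0.0135 h⁻¹ (as a fraction of the starting material charged), which held for 30 h gives 40.5 %, far more than the 9.0 % read there.

| flask | starting material | coupling partner | capture agent | remark | time |
|---|---|---|---|---|---|
| winter | 0.20 M | 0.20 M | 0.010 M | the very flask that is asked about, followed so far |  |
| noon | 0.20 M | 0.20 M | 0.0050 M | run made earlier |  |
| flask | 0.20 M | 0.200 M | 0.0100 M |  | 30 h |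

- winter (time / h: bis adduct / %): 4.00: 4.7; 5.00: 5.5; 6.00: 7.7
- noon (time / h: bis adduct / %): 4.00: 5.4; 6.00: 7.1; 12.0: 11.0; 20.0: 10.5; 30.0: 9.0

(standard deviation of a reading: 0.3 percentage points)

1. the moment within 30 h at which there is most bis adduct
2. the amount of bis adduct, in percent of the starting material charged, at that time

- Between 6.00 h and 12.0 h, the noon rate is 0.00650 h⁻¹, slower by a factor of 2.08; between 12.0 h and 20.0 h, it reads −6.25 × 10⁻⁴ h⁻¹, a drop of 0.5 percentage points against a scatter of 0.3 points per reading, so this change of sign is only a reading.
- Interpolating between the midpoints of those intervals, I put the zero of the noon rate at 15.4 h.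
- With twice the capture agent, the winter flask reads 4.7 % against 5.4 % at 4.00 h, then 7.7 % against 7.1 % at 6.00 h. These differences have opposite signs and a scatter of 0.3 points per reading, so I expect the winter flask to turn near 15.4 h too.
- My fall constant λ, an apparent first-order constant, is the fractional loss of bis adduct per hour after the peak, net of what is still formed: from the noon tail, λ = 0.0154 h⁻¹.
- Putting my turning time back in, λ carries the noon reading at 20.0 h up to a peak of 11.3 %, and I expect about the same peak in the winter flask.
- The forecast gives 26 h and 14.8 %, against my 15.4 h and 11.3 %, on the ground, said of the capture agent, that “Doubling it should postpone exhaustion to at least about 24 h”.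
- The winter flask peaks at 16.6 h with 11.1 %.

    starting material + coupling partner → mono adduct (k = 2.00 × 10⁻⁴ M⁻¹ s⁻¹)
    coupling partner + mono adduct → bis adduct (k = 1.40 × 10⁻⁴ M⁻¹ s⁻¹)
    coupling partner + bis adduct → tris adduct (k = 1.20 × 10⁻⁴ M⁻¹ s⁻¹)
    coupling partner + tris adduct → tetra adduct (k = 1.30 × 10⁻⁵ M⁻¹ s⁻¹)
    mono adduct → side product (k = 7.30 × 10⁻⁶ s⁻¹)
    mono adduct + capture agent → trapped intermediate (k = 4.30 × 10⁻⁵ M⁻¹ s⁻¹)
    bis adduct → over-reaction product (k = 8.40 × 10⁻⁶ s⁻¹)

- With half the capture agent, the peak comes at 16.7 h, and the step through the trapped intermediate makes no difference to that time. From the peak to 30 h, λ gives 9.03 %, and the winter flask holds 9.21 %. Carried on from there to 5.0 d, λ gives 2.30 %, and the same flask left that long holds 0.692 %.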